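**Remarks on the chemistry.** The target is taken as the open 5‑hydroxy‑2‑ketone that is drawn; a transannular hemiketal, if it forms, is treated as an equilibrium form of the same compound. Locants used below: ring B = C1–C10 (C2 ketone, C5 carbinol, C6 lactone O–CH, C7, C8 ester carbon, C9 CH2); ring A = lactone (C6, C7, C11, C12, O) with C13 as the methylidene carbon; C14 = methyl on C10; C15 = methyl on C4. The target is (5S,6R,7R,8S), 1(10)Z, 3Z, with a cis‑fused lactone.

## Retrosynthetic overview

1. 27 ⇐ 26 (desilylation) ⇐ 24: the C8–C9 bond of ring B is made by intramolecular vinylogous Mukaiyama‑type addition of C9 to a C8 acyloxycarbenium ion. The enabling feature is that C8–O sits in the vinylogous aldol (δ) position of the C2 ketone through the C1=C10 bond inside the ten‑membered ring, so C9 is the γ carbon of a C2 dienolate and C8 an aldehyde‑level carbon.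
2. 24 ⇐ keto aldehyde 20: the aldehyde is masked as its bis‑tiglate acylal (this also brings the C8 ester), and the deconjugated methallyl ketone is enolized regiospecifically at C1.
3. 20 ⇐ 16 + 7: C4–C5 bond by Nozaki–Hiyama–Kishi coupling (sets C5, brings the Z C3=C4 bond), then silyl and oxidation‑level adjustments.
4. 16 ⇐ 11 + 12: ring A (cis α‑methylene‑γ‑butyrolactone, C6–C7 bond) by indium Barbier allylation and lactonization; the glyceraldehyde carbon is then cleaved off.
5. Ring order: ring A (lactone) in step 7, ring B (ten‑membered carbocycle) in step 16.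

Key step: step 16

## Route

Step 1
Reactants: 1 but‑2‑yn‑1‑ol
Product: 3 (Z)‑3‑iodobut‑2‑en‑1‑ol, via cyclic vinylalanate 2 (not isolated)
Conditions: NaAlH2(OCH2CH2OMe)2, THF, 0 °C to rt; then I2, THF, −78 °C to rt
Reagents that add atoms: iodine, II
Why: Hydroxyl‑directed trans‑hydroalumination places aluminium on the distal alkyne carbon in a five‑membered alanate, and iodinolysis with retention should give the Z vinyl iodide (I cis to CH2OH), the source of the Z C3=C4 geometry.

Step 2
Reactants: 3 (Z)‑3‑iodobut‑2‑en‑1‑ol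
Product: 4 (Z)‑3‑iodobut‑2‑enal
Conditions: MnO2 (activated, excess), CH2Cl2, rt, dark; used crude
Reagents that add atoms: none
Why: Allylic oxidation with MnO2 is neutral and should keep the Z geometry of the sensitive β‑iodoenal.

Step 3
Reactants: 4 (Z)‑3‑iodobut‑2‑enal; 5 2‑methylallylmagnesium chloride
Product: 6 (Z)‑2‑iodo‑6‑methylhepta‑2,6‑dien‑4‑ol (racemic)
Conditions: THF, −78 °C; aq. NH4Cl
Reagents that add atoms: none
Why: Grignard 1,2‑addition of an allylic magnesium reagent to the enal; the new carbinol carbon (later C2) is racemic, which is harmless because it becomes the ketone in step 12.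

Step 4
Reactants: 6 (Z)‑2‑iodo‑6‑methylhepta‑2,6‑dien‑4‑ol
Product: 7 triethyl{[(Z)‑2‑iodo‑6‑methylhepta‑2,6‑dien‑4‑yl]oxy}silane (racemic)
Conditions: TESCl, imidazole, CH2Cl2, 0 °C
Reagents that add atoms: chlorotriethylsilane, CC[Si](Cl)(CC)CC
Why: Standard silylation of a secondary alcohol; the TES group is chosen so that it leaves together with the primary TBS group in step 11.

Step 5
Reactants: 8 methyl acrylate; 9 (tert‑butyldimethylsilyloxy)acetaldehyde
Product: 10 methyl 4‑[(tert‑butyldimethylsilyl)oxy]‑3‑hydroxy‑2‑methylidenebutanoate (racemic)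
Conditions: DABCO (0.5 equiv), neat methyl acrylate, rt
Reagents that add atoms: none
Why: Morita–Baylis–Hillman reaction of an activated α‑oxygenated aldehyde; the racemic carbinol centre is lost in step 6.

Step 6
Reactants: 10 Morita–Baylis–Hillman alcohol
Product: 11 methyl (Z)‑2‑(bromomethyl)‑4‑[(tert‑butyldimethylsilyl)oxy]but‑2‑enoate
Conditions: NBS, Me2S, CH2Cl2, 0 °C to rt
Reagents that add atoms: N‑bromosuccinimide, O=C1CCC(=O)N1Br
Why: Corey–Kim‑type activation of the alcohol and SN2′ delivery of bromide should give the rearranged Z allylic bromide (ester trans to CH2OTBS), as is usual for Baylis–Hillman alcohols.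

Step 7
Reactants: 11 allylic bromide; 12 (S)‑2,2‑dimethyl‑1,3‑dioxolane‑4‑carbaldehyde (2,3‑O‑isopropylidene‑L‑glyceraldehyde)
Product: 14 (4R,5R)‑4‑{[(tert‑butyldimethylsilyl)oxy]methyl}‑5‑[(4S)‑2,2‑dimethyl‑1,3‑dioxolan‑4‑yl]‑3‑methylideneoxolan‑2‑one (cis lactone), via hydroxy ester 13 (not isolated)
Conditions: In powder, THF/H2O (1:1), rt; then PPTS (cat.), toluene, 60 °C
Reagents that add atoms: none
Why: Barbier allylation through a chair transition state of the Z‑configured 2‑(methoxycarbonyl)allylindium should give the syn adduct (C6/C7, hence the cis lactone), with Felkin–Anh attack anti to the dioxolane C–O bond setting C6 from the (S) centre; acid‑catalysed lactonization then closes ring A.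

Step 8
Reactants: 14 cis lactone acetonide
Product: 16 (2R,3R)‑3‑{[(tert‑butyldimethylsilyl)oxy]methyl}‑4‑methylidene‑5‑oxooxolane‑2‑carbaldehyde, via diol 15 (not isolated)
Conditions: H5IO6 (1.5 equiv), EtOAc, 0 °C to rt; used crude
Reagents that add atoms: none
Why: Periodic acid cleaves the terminal acetonide and the resulting glycol in one pot (Malaprade cleavage), turning the spent glyceraldehyde carbon into the C5 aldehyde without touching the C6 and C7 centres.

Step 9
Reactants: 16 lactone aldehyde; 7 Z vinyl iodide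
Product: 17 (4R,5R)‑4‑{[(tert‑butyldimethylsilyl)oxy]methyl}‑5‑[(1S,2Z)‑1‑hydroxy‑2,6‑dimethyl‑4‑[(triethylsilyl)oxy]hepta‑2,6‑dien‑1‑yl]‑3‑methylideneoxolan‑2‑one (both epimers at the TES‑bearing carbon)
Conditions: CrCl2 (4 equiv), NiCl2 (2 mol %), DMSO/THF, rt
Reagents that add atoms: none
Why: Nozaki–Hiyama–Kishi coupling is chemoselective for the aldehyde and keeps the alkene geometry, and Felkin–Anh addition anti to the C6–O bond should give the 5,6‑anti (5S) alcohol.

Step 10
Reactants: 17 allylic alcohol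
Product: 18 the C5 tert‑butyldimethylsilyl ether of 17
Conditions: TBSOTf, 2,6‑lutidine, CH2Cl2, −78 °C
Reagents that add atoms: tert‑butyldimethylsilyl triflate, CC(C)(C)[Si](C)(C)OS(=O)(=O)C(F)(F)F
Why: Silyl triflate silylation of a hindered secondary alcohol; the C5 oxygen must stay blocked so that the Z γ‑oxy enone made later cannot close to a lactol or furan.

Step 11
Reactants: 18 tris‑silyl ether
Product: 19 (4R,5R)‑5‑[(1S,2Z)‑1‑[(tert‑butyldimethylsilyl)oxy]‑4‑hydroxy‑2,6‑dimethylhepta‑2,6‑dien‑1‑yl]‑4‑(hydroxymethyl)‑3‑methylideneoxolan‑2‑one (both epimers at the carbinol)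
Conditions: HF·pyridine, pyridine, THF, 0 °C
Reagents that add atoms: none
Why: Selective desilylation, since a primary TBS ether and a secondary TES ether are cleaved much faster than the hindered secondary TBS ether at C5.

Step 12
Reactants: 19 diol
Product: 20 (2R,3S)‑2‑[(1S,2Z)‑1‑[(tert‑butyldimethylsilyl)oxy]‑2,6‑dimethyl‑4‑oxohepta‑2,6‑dien‑1‑yl]‑4‑methylidene‑5‑oxooxolane‑3‑carbaldehyde
Conditions: Dess–Martin periodinane (3 equiv), pyridine, CH2Cl2, 0 °C to rt; used without chromatography
Reagents that add atoms: none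
Why: Double Dess–Martin oxidation makes the C8 aldehyde and the C2 ketone at once, the two C2 epimers converge on one compound, and the buffered neutral conditions should leave the methallyl ketone deconjugated.

Step 13
Reactants: 21 tiglic acid
Product: 22 tiglic anhydride
Conditions: tigloyl chloride (1.0 equiv), pyridine (1.1 equiv), Et2O, 0 °C to rt; filtration and concentration
Reagents that add atoms: tigloyl chloride [(E)‑2‑methylbut‑2‑enoyl chloride], C/C=C(\C)C(=O)Cl
Why: Nucleophilic acyl substitution of the acid chloride by the pyridinium carboxylate should give the symmetric anhydride with both E double bonds unchanged, one tigloyl unit coming from the acid and the other from the chloride.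

Step 14
Reactants: 20 keto aldehyde; 22 tiglic anhydride
Product: 23 {(2R,3S)‑2‑[(1S,2Z)‑1‑[(tert‑butyldimethylsilyl)oxy]‑2,6‑dimethyl‑4‑oxohepta‑2,6‑dien‑1‑yl]‑4‑methylidene‑5‑oxooxolan‑3‑yl}methylene bis[(E)‑2‑methylbut‑2‑enoate] (C8 bis‑tiglate acylal)
Conditions: Sc(OTf)3 (2 mol %), CH2Cl2, 0 °C
Reagents that add atoms: none
Why: Lewis‑acid‑catalysed acylal formation is selective for aldehydes over ketones; it removes the acidity of C7–H and the β‑elimination pathway, and it installs the tiglate that ends on C8.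

Step 15
Reactants: 23 acylal ketone
Product: 24 the (1S,2Z,4Z)‑1,4‑bis[(tert‑butyldimethylsilyl)oxy]‑2,6‑dimethylhepta‑2,4,6‑trien‑1‑yl analogue of 23 (cross‑conjugated silyl dienol ether; the C1=C2 geometry is expected Z and is lost in step 16)
Conditions: TBSOTf (1.3 equiv), Et3N (2.5 equiv), CH2Cl2, −78 to −20 °C; Et3N‑deactivated silica
Reagents that add atoms: tert‑butyldimethylsilyl triflate, CC(C)(C)[Si](C)(C)OS(=O)(=O)C(F)(F)F
Why: Soft enolization with silyl triflate and amine occurs at C1, the only CH2 flanked by the carbonyl and an alkene, so the 2‑silyloxytriene is formed regiospecifically while the acylal has no enolizable site.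

Step 16
Reactants: 24 silyl dienol ether acylal
Product: 26 5‑O‑tert‑butyldimethylsilyl ether of the target (ring B closed; 8S tiglate; 1(10)Z), via acyloxycarbenium triflate 25 (not isolated)
Conditions: TMSOTf (0.3 equiv), 2,6‑di‑tert‑butyl‑4‑methylpyridine (0.5 equiv), CH2Cl2, −78 to −40 °C, slow addition of 24 (final 1 mM); aq. NaHCO3
Reagents that add atoms: none
Why: Proposed new method: catalytic TMSOTf ionizes the gem‑bis(tigloyloxy) carbon C8 of 24 to the acyloxycarbenium ion 25, the terminal carbon C9 of the cross‑conjugated 2‑silyloxytriene adds to it (γ attack of a silyl dienol ether, a vinylogous Mukaiyama addition), and loss of the silyl group to the departing tiglate restores the C2 ketone and the silyl triflate, so that the C8–C9 bond, the C1=C10 double bond and the C8 tiglate of the target arise together. The closest known reaction types are Lewis‑acid‑promoted additions of silyl enol ethers and allylsilanes to acylals, which give β‑acyloxy ketones and homoallylic esters, and intramolecular vinylogous Mukaiyama aldol closures onto aldehydes or acetals; their combination in one ten‑membered ring closure has not been shown. Ring B closes in a 10‑exo‑trig mode at the oxocarbenium carbon, with the reacting diene unit inside the new ring. The new C1=C10 bond should be Z because only the s‑cis conformer about C10–C1 lets C9 reach C8 across the short tether (cis C3=C4 bond, cis‑fused lactone), and a ten‑membered ring accommodates a cis alkene far better than a trans one. The C8 centre is controlled by C7 and by the ring: C9 adds anti to the C7–C11 bond on the face that keeps H8 inside and the acyloxy group outside the nascent ring, which is 8S. The step needs γ over α attack and ring closure over oligomerization: γ attack is the normal course of silyl dienol ethers and α attack would close a more strained eight‑membered ring, the dienol ether was made regiospecifically from the deconjugated ketone, the acylal has no enolizable or eliminable position, and slow addition keeps the substrate near 1 mM.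

Step 17
Reactants: 26 silyl‑protected macrocycle
Product: 27 target, (5S,6R,7R,8S)‑5‑hydroxy‑2‑oxo‑8‑tigloyloxygermacra‑1(10)Z,3Z,11(13)‑trien‑12,6‑olide
Conditions: HF·pyridine, pyridine, THF, 0 °C to rt
Reagents that add atoms: none
Why: Buffered fluoride desilylation of the secondary allylic TBS ether should leave the tiglate, the methylidene lactone and the dienone untouched.

## Compound list

1 | but‑2‑yn‑1‑ol | CC#CCO | starting material
2 | cyclic vinylalanate (sodium salt) | C/C1=C/CO[Al-]1(OCCOC)OCCOC.[Na+] | intermediate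
3 | (Z)‑3‑iodobut‑2‑en‑1‑ol | C/C(I)=C/CO | intermediate
4 | (Z)‑3‑iodobut‑2‑enal | C/C(I)=C/C=O | intermediate
5 | 2‑methylallylmagnesium chloride | C=C(C)C[Mg]Cl | starting material
6 | (Z)‑2‑iodo‑6‑methylhepta‑2,6‑dien‑4‑ol (racemic) | C/C(I)=C/C(O)CC(C)=C | intermediate
7 | triethyl{[(Z)‑2‑iodo‑6‑methylhepta‑2,6‑dien‑4‑yl]oxy}silane (racemic) | C/C(I)=C/C(O[Si](CC)(CC)CC)CC(C)=C | intermediate
8 | methyl acrylate | C=CC(=O)OC | starting material
9 | (tert‑butyldimethylsilyloxy)acetaldehyde | O=CCO[Si](C)(C)C(C)(C)C | starting material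
10 | methyl 4‑[(tert‑butyldimethylsilyl)oxy]‑3‑hydroxy‑2‑methylidenebutanoate (racemic) | C=C(C(=O)OC)C(O)CO[Si](C)(C)C(C)(C)C | intermediate
11 | methyl (Z)‑2‑(bromomethyl)‑4‑[(tert‑butyldimethylsilyl)oxy]but‑2‑enoate | COC(=O)/C(CBr)=C/CO[Si](C)(C)C(C)(C)C | intermediate
12 | (S)‑2,2‑dimethyl‑1,3‑dioxolane‑4‑carbaldehyde | O=C[C@@H]1COC(C)(C)O1 | starting material
13 | methyl (3R,4R)‑3‑{[(tert‑butyldimethylsilyl)oxy]methyl}‑4‑[(4S)‑2,2‑dimethyl‑1,3‑dioxolan‑4‑yl]‑4‑hydroxy‑2‑methylidenebutanoate | C=C(C(=O)OC)[C@H](CO[Si](C)(C)C(C)(C)C)[C@@H](O)[C@@H]1COC(C)(C)O1 | intermediate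
14 | (4R,5R)‑4‑{[(tert‑butyldimethylsilyl)oxy]methyl}‑5‑[(4S)‑2,2‑dimethyl‑1,3‑dioxolan‑4‑yl]‑3‑methylideneoxolan‑2‑one | C=C1C(=O)O[C@@H]([C@@H]2COC(C)(C)O2)[C@H]1CO[Si](C)(C)C(C)(C)C | intermediate
15 | (4R,5R)‑4‑{[(tert‑butyldimethylsilyl)oxy]methyl}‑5‑[(1S)‑1,2‑dihydroxyethyl]‑3‑methylideneoxolan‑2‑one | C=C1C(=O)O[C@@H]([C@@H](O)CO)[C@H]1CO[Si](C)(C)C(C)(C)C | intermediate
16 | (2R,3R)‑3‑{[(tert‑butyldimethylsilyl)oxy]methyl}‑4‑methylidene‑5‑oxooxolane‑2‑carbaldehyde | C=C1C(=O)O[C@@H](C=O)[C@H]1CO[Si](C)(C)C(C)(C)C | intermediate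
17 | C5 alcohol (5S; C2 epimers; C2‑OTES, C8‑OTBS) | C=C1C(=O)O[C@@H]([C@@H](O)/C(C)=C\C(O[Si](CC)(CC)CC)CC(C)=C)[C@H]1CO[Si](C)(C)C(C)(C)C | intermediate
18 | C5 TBS ether of 17 | C=C1C(=O)O[C@@H]([C@@H](O[Si](C)(C)C(C)(C)C)/C(C)=C\C(O[Si](CC)(CC)CC)CC(C)=C)[C@H]1CO[Si](C)(C)C(C)(C)C | intermediate
19 | C2,C8 diol (C5‑OTBS; C2 epimers) | C=C1C(=O)O[C@@H]([C@@H](O[Si](C)(C)C(C)(C)C)/C(C)=C\C(O)CC(C)=C)[C@H]1CO | intermediate
20 | keto aldehyde (C2 methallyl ketone, C8 aldehyde, C5‑OTBS) | C=C1C(=O)O[C@@H]([C@@H](O[Si](C)(C)C(C)(C)C)/C(C)=C\C(=O)CC(C)=C)[C@H]1C=O | intermediate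
21 | tiglic acid, (E)‑2‑methylbut‑2‑enoic acid | C/C=C(\C)C(=O)O | starting material
22 | tiglic anhydride | C/C=C(\C)C(=O)OC(=O)/C(C)=C/C | intermediate
23 | C8 bis‑tiglate acylal of 20 | C=C1C(=O)O[C@@H]([C@@H](O[Si](C)(C)C(C)(C)C)/C(C)=C\C(=O)CC(C)=C)[C@H]1C(OC(=O)/C(C)=C/C)OC(=O)/C(C)=C/C | intermediate
24 | cross‑conjugated TBS dienol ether of 23 | C=C1C(=O)O[C@@H]([C@@H](O[Si](C)(C)C(C)(C)C)/C(C)=C\C(O[Si](C)(C)C(C)(C)C)=C\C(C)=C)[C@H]1C(OC(=O)/C(C)=C/C)OC(=O)/C(C)=C/C | intermediate
25 | C8 acyloxycarbenium triflate | C=C1C(=O)O[C@@H]([C@@H](O[Si](C)(C)C(C)(C)C)/C(C)=C\C(O[Si](C)(C)C(C)(C)C)=C\C(C)=C)[C@H]1C=[O+]C(=O)/C(C)=C/C.[O-]S(=O)(=O)C(F)(F)F | intermediate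
26 | 5‑O‑TBS ether of the target | C=C1C(=O)O[C@@H]2[C@H]1[C@@H](OC(=O)/C(C)=C/C)C/C(C)=C\C(=O)/C=C(/C)[C@@H]2O[Si](C)(C)C(C)(C)C | intermediate
27 | CNP0230565.3, (5S,6R,7R,8S)‑5‑hydroxy‑2‑oxo‑8‑tigloyloxygermacra‑1(10)Z,3Z,11(13)‑trien‑12,6‑olide | C=C1C(=O)O[C@@H]2[C@H]1[C@@H](OC(=O)/C(C)=C/C)C/C(C)=C\C(=O)/C=C(/C)[C@@H]2O | target

## Step count and risks

Total steps: 17. Longest linear sequence: 12 steps (steps 5–12 and 14–17).

**Step 16 (proposed new method).** What may go wrong: the C8 cation may be captured by the O5 silyl ether oxygen to give a cyclic acetal, C1 may attack instead of C9, intermolecular reaction may win over ring closure, or the wrong face of C8 may be attacked. The fallback closes the same bond by a classical vinylogous Mukaiyama aldol reaction on the free aldehyde and sets out from diol 19. The primary hydroxyl is acylated selectively with allyl chloroformate and pyridine to give the allyl carbonate F1. Dess–Martin oxidation of the secondary alcohol gives the methallyl ketone F2. Soft enolization (TBSOTf, Et3N) gives the silyl dienol ether carbonate F3. Pd(PPh3)4 (zerovalent palladium) with dimedone removes the carbonate to give the primary alcohol F4. Pyridine‑buffered Dess–Martin oxidation gives the dienol ether aldehyde F5. BF3·OEt2 in CH2Cl2 at −78 °C under high dilution should then close ring B to the 8‑hydroxy macrocycle F6. Acylation of F6 with anhydride 22 and DMAP returns to 26.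

**Step 14.** What may go wrong: slow addition of the hindered unsaturated anhydride, Lewis‑acid cleavage of the C5 silyl ether, or isomerization of the methallyl ketone into conjugation. The fallback sets out from 20 and builds the acylal in two substitution steps. Tigloyl chloride with catalytic ZnCl2 adds across the aldehyde to give the 1‑chloroalkyl tiglate F7. Displacement of chloride by cesium tiglate F8 (from 21 and Cs2CO3) in DMF returns to 23.

**Step 9.** What may go wrong: poor facial selectivity at C5 in the chromium addition. The fallback sets out from the C5 epimer mixture of 17 and replaces substrate control by reagent control. Dess–Martin oxidation gives the C5 enone F9. Corey–Bakshi–Shibata reduction with (S)‑2‑methyl‑CBS‑oxazaborolidine and catecholborane in toluene at −78 °C should return the 5S alcohol 17; the antipodal catalyst is used if the alkenyl arm does not act as the large substituent.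

## Further compounds

F1 | step 16 | C8 allyl carbonate of diol 19 | C=C1C(=O)O[C@@H]([C@@H](O[Si](C)(C)C(C)(C)C)/C(C)=C\C(O)CC(C)=C)[C@H]1COC(=O)OCC=C
F2 | step 16 | C2 methallyl ketone, C8 allyl carbonate | C=C1C(=O)O[C@@H]([C@@H](O[Si](C)(C)C(C)(C)C)/C(C)=C\C(=O)CC(C)=C)[C@H]1COC(=O)OCC=C
F3 | step 16 | TBS dienol ether, C8 allyl carbonate | C=C1C(=O)O[C@@H]([C@@H](O[Si](C)(C)C(C)(C)C)/C(C)=C\C(O[Si](C)(C)C(C)(C)C)=C\C(C)=C)[C@H]1COC(=O)OCC=C
F4 | step 16 | TBS dienol ether, C8 primary alcohol | C=C1C(=O)O[C@@H]([C@@H](O[Si](C)(C)C(C)(C)C)/C(C)=C\C(O[Si](C)(C)C(C)(C)C)=C\C(C)=C)[C@H]1CO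
F5 | step 16 | TBS dienol ether, C8 aldehyde | C=C1C(=O)O[C@@H]([C@@H](O[Si](C)(C)C(C)(C)C)/C(C)=C\C(O[Si](C)(C)C(C)(C)C)=C\C(C)=C)[C@H]1C=O
F6 | step 16 | 8‑hydroxy macrocycle, 5‑O‑TBS | C=C1C(=O)O[C@@H]2[C@H]1[C@@H](O)C/C(C)=C\C(=O)/C=C(/C)[C@@H]2O[Si](C)(C)C(C)(C)C
F7 | step 14 | C8 1‑chloroalkyl tiglate of 20 (C8 epimers) | C=C1C(=O)O[C@@H]([C@@H](O[Si](C)(C)C(C)(C)C)/C(C)=C\C(=O)CC(C)=C)[C@H]1C(Cl)OC(=O)/C(C)=C/C
F8 | step 14 | cesium tiglate | C/C=C(\C)C(=O)[O-].[Cs+]
F9 | step 9 | C5 enone from 17 (C2 epimers) | C=C1C(=O)O[C@@H](C(=O)/C(C)=C\C(O[Si](CC)(CC)CC)CC(C)=C)[C@H]1CO[Si](C)(C)C(C)(C)C
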